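**Retrosynthetic overview**

1. Ring B is labelled C1' = CH on the C=CH2 carbon, C3' = CHBr, C4' = C(CH3)OH. Its oxygen sits para to C1' and its bromine sits on only one neighbour of C4'. This is the imprint of a cyclohex-3-enyl silyl ether (C3'=C4') made from a 2-silyloxybutadiene and a vinyl ketone whose carbonyl carbon later becomes the C=CH2 carbon.
2. Target ⇒ desilylation; C4'–CH3 by methyl Grignard addition to the equatorial α-bromoketone; C3'–Br by bromination of the enol silane and bromide exchange; C=O → C=CH2 ⇒ the ketone that joins ring A to the ring-B enol silane.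
3. That ketone ⇒ catalytic asymmetric Diels–Alder reaction (forming C1'–C2' and C5'–C6') of the ring-A vinyl ketone with 2-(triisopropylsilyloxy)buta-1,3-diene.
4. Ring A is labelled C1 = C(CH3)OH, C2 = CHOH, C3 = CH–CH2, C4 = CH–isopropenyl, and it is a p-menthane. Vinyl ketone ⇒ Weinreb amide ⇒ C3 alkylation and C2 reduction of a 1-silyloxy-p-menth-8-en-2-one ⇒ the epoxide of (S)-carvone.
5. Ring order: ring A is taken intact from the chiral pool. Ring B is the only ring formed, and it forms in the key step.

Key step: step 10

Assumption: the facial sense of the (S)-configured oxazaborolidinium catalyst toward vinyl ketones is taken from the α-C–H···O binding model used for acrylates and acyclic enones; if it proves opposite, the equally available (R)-configured catalyst is used with no other change.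

**Step 1**
Reactants: 1 (S)-(+)-carvone
Product: 2 (1S,4S,6S)-1-methyl-4-(prop-1-en-2-yl)-7-oxabicyclo[4.1.0]heptan-2-one (oxirane trans to isopropenyl)
Conditions: 30% aq. H2O2, NaOH (cat.), MeOH, 0 °C
Reagents that add atoms: hydrogen peroxide, OO
Why: Weitz–Scheffer nucleophilic epoxidation, in which hydroperoxide adds axially to the β-carbon C6 anti to the C4 isopropenyl group, so the C1–O bond is set trans to isopropenyl while the unactivated isopropenyl alkene is left alone.

**Step 2**
Reactants: 2 carvone epoxide
Product: 4 (1S,4S)-1-methyl-4-(prop-1-en-2-yl)cyclohexane-1,2-diol (both C2 epimers), via epoxy alcohol 3 (not isolated)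
Conditions: LiAlH4, THF, 0 → 66 °C; aq. potassium sodium tartrate work-up
Reagents that add atoms: none
Why: Carbonyl reduction followed by SN2 hydride opening of the trisubstituted epoxide at its secondary carbon C6 (through the half-chair with pseudoaxial isopropenyl) rather than at the fully substituted C1, so the C1–O bond and its configuration are kept; the C2 mixture does not matter because C2 is reoxidised.

**Step 3**
Reactants: 4 diol
Product: 5 (2S,5S)-2-hydroxy-2-methyl-5-(prop-1-en-2-yl)cyclohexan-1-one
Conditions: IBX, DMSO, 23 °C
Reagents that add atoms: none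
Why: IBX oxidation of a 1,2-diol to the α-ketol without glycol cleavage; only the secondary C2 carbinol can be oxidised, and both epimers converge on one ketone.

**Step 4**
Reactants: 5 α-hydroxy ketone
Product: 6 (2S,5S)-2-methyl-5-(prop-1-en-2-yl)-2-(triethylsilyloxy)cyclohexan-1-one
Conditions: Et3SiOTf, 2,6-lutidine, CH2Cl2, −78 → 0 °C
Reagents that add atoms: triethylsilyl trifluoromethanesulfonate, CC[Si](CC)(CC)OS(=O)(=O)C(F)(F)F
Why: Silyl triflate silylation of a tertiary alcohol, which blocks O-alkylation and α-ketol rearrangement in the enolate step.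

**Step 5**
Reactants: 6 silyloxy ketone; 7 2-bromo-N-methoxy-N-methylacetamide
Product: 9 2-[(1R,3S,6S)-3-methyl-2-oxo-6-(prop-1-en-2-yl)-3-(triethylsilyloxy)cyclohexyl]-N-methoxy-N-methylacetamide, via lithium enolate 8 (not isolated)
Conditions: LiN(iPr)2, THF, −78 °C; then 7, DMPU, −78 → −20 °C
Reagents that add atoms: none
Why: Lithium enolate alkylation in which C3 is the only enolisable position (C1 is quaternary) and the α-bromo amide approaches anti to the adjacent C4 isopropenyl group, giving the trans C3/C4 product; this is also the diequatorial thermodynamic epimer, so any cis material can be equilibrated at C3.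

**Step 6**
Reactants: 9 keto amide
Product: 10 2-[(1R,2S,3S,6S)-2-hydroxy-3-methyl-6-(prop-1-en-2-yl)-3-(triethylsilyloxy)cyclohexyl]-N-methoxy-N-methylacetamide
Conditions: NaBH4, MeOH, 0 °C; crude product silylated at once
Reagents that add atoms: none
Why: Borohydride reduction in the chair that has isopropenyl, the C3 arm and OSiEt3 equatorial and the C1 methyl axial; hydride enters axially on the face opposite that methyl and gives the equatorial C2–OH, trans to both C1–O and the C3 arm, and the Weinreb amide is inert.

**Step 7**
Reactants: 10 hydroxy amide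
Product: 11 N-methoxy-N-methyl-2-[(1R,2S,3S,6S)-3-methyl-6-(prop-1-en-2-yl)-2,3-bis(triethylsilyloxy)cyclohexyl]acetamide
Conditions: Et3SiOTf, 2,6-lutidine, CH2Cl2, 0 °C
Reagents that add atoms: triethylsilyl trifluoromethanesulfonate, CC[Si](CC)(CC)OS(=O)(=O)C(F)(F)F
Why: Silyl triflate silylation of the hindered secondary alcohol, which also removes the chance of γ-lactonisation onto the amide.

**Step 8**
Reactants: 11 bis-silyl Weinreb amide
Product: 13 1-[(1R,2S,3S,6S)-3-methyl-6-(prop-1-en-2-yl)-2,3-bis(triethylsilyloxy)cyclohexyl]but-3-en-2-one, via magnesium hemiaminal 12 (not isolated)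
Conditions: CH2=CHMgBr, THF, 0 °C; inverse quench into cold aq. citric acid
Reagents that add atoms: vinylmagnesium bromide, C=C[Mg]Br
Why: Weinreb ketone synthesis in which the chelated tetrahedral adduct stops over-addition, and the acidic inverse quench protonates the released amine before it can add to the new enone.

**Step 9**
Reactants: 14 methyl vinyl ketone
Product: 15 2-(triisopropylsilyloxy)buta-1,3-diene
Conditions: iPr3SiOTf, Et3N, Et2O, 0 → 23 °C
Reagents that add atoms: triisopropylsilyl trifluoromethanesulfonate, CC(C)[Si](C(C)C)(C(C)C)OS(=O)(=O)C(F)(F)F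
Why: Soft enolisation and O-silylation of an enone at its only enolisable position gives the cross-conjugated silyloxydiene.

**Step 10**
Reactants: 13 ring-A vinyl ketone; 15 2-(triisopropylsilyloxy)buta-1,3-diene
Product: 16 2-[(1R,2S,3S,6S)-3-methyl-6-(prop-1-en-2-yl)-2,3-bis(triethylsilyloxy)cyclohexyl]-1-[(1R)-4-(triisopropylsilyloxy)cyclohex-3-en-1-yl]ethan-1-one
Conditions: (S)-3,3-diphenyl-1-(2-methylphenyl)tetrahydro-1H,3H-pyrrolo[1,2-c][1,3,2]oxazaborole (C24H24BNO, 20 mol %), (CF3SO2)2NH (17 mol %), 15 (3 equiv), CH2Cl2, −78 → −20 °C
Reagents that add atoms: none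
Why: The N-protonated oxazaborolidine binds the carbonyl oxygen of 13 at boron through the lone pair on the vinyl side, with the vinyl α-C–H held against the catalyst ring oxygen, so the s-trans enone lies over one phenyl group and 15 adds to the open face in a concerted but asynchronous [4π+2π] cycloaddition. The closest known reaction type is the oxazaborolidinium-catalysed Diels–Alder addition of 2-(triisopropylsilyloxy)butadiene to acrylates and acyclic enones. Ring B, a six-membered carbocycle, closes by intermolecular suprafacial [4+2] union in which C1'–C2' and C5'–C6' form in the same event. C1', the only new stereocentre, is fixed by the catalyst, which exposes the Si face of the enone α-carbon and so gives the (R) configuration, while the ring-A stereocentres begin at the β-position of the ketone and are too remote to compete. The step needs para regioselectivity, secured by the 2-silyloxy group, which puts the largest diene HOMO coefficient on the CH2 terminus next to C–OSi and pairs it with the enone β-carbon, leaving the enol double bond at C3'=C4'; no endo/exo question arises because all reacting termini are unsubstituted. It also needs chemoselectivity, secured because only the conjugated alkene of 13 is activated (isopropenyl is not) and because keeping (CF3SO2)2NH below the amount of oxazaborolidine at low temperature leaves no free acid to attack the triethylsilyl ethers or the enol silane.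

**Step 11**
Reactants: 16 Diels–Alder ketone
Product: 17 1,1-disubstituted alkene: the C=O of 16 replaced by C=CH2, ring-B enol silane and (1'R) centre unchanged
Conditions: Cp2TiMe2, toluene, 70 °C, dark
Reagents that add atoms: dimethyltitanocene, C[Ti+2]C.c1cc[cH-]c1.c1cc[cH-]c1
Why: Petasis methylenation through Cp2Ti=CH2 and an oxatitanacyclobutane is neither basic nor acidic, so the enolisable C1' centre, the enol silane and the silyl ethers are preserved.

**Step 12**
Reactants: 17 triene enol silane
Product: 18 (2S,4R)-2-bromo-4-{3-[(1R,2S,3S,6S)-3-methyl-6-(prop-1-en-2-yl)-2,3-bis(triethylsilyloxy)cyclohexyl]prop-1-en-2-yl}cyclohexan-1-one (Br axial, trans to the C1' substituent)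
Conditions: NBS, NaHCO3, THF, −78 → −20 °C, dark
Reagents that add atoms: N-bromosuccinimide, O=C1CCC(=O)N1Br
Why: Electrophilic α-bromination of a regiodefined silyl enol ether puts bromine on C3' only and outruns the two 1,1-disubstituted alkenes; axial attack on the half-chair with the C1' substituent equatorial should favour the trans bromide 18, and any cis epimer 19 formed is pooled with the product of step 13.

**Step 13**
Reactants: 18 axial bromoketone
Product: 19 (2R,4R)-2-bromo-4-{3-[(1R,2S,3S,6S)-3-methyl-6-(prop-1-en-2-yl)-2,3-bis(triethylsilyloxy)cyclohexyl]prop-1-en-2-yl}cyclohexan-1-one (Br equatorial, cis to the C1' substituent)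
Conditions: LiBr, DMF, 23 °C; chromatography, recovered 18 resubmitted
Reagents that add atoms: lithium bromide, [Li+].[Br-]
Why: Degenerate Finkelstein-type SN2 bromide exchange inverts C3' under neutral conditions, and the polar medium raises the share of the dipole-aligned equatorial epimer; the equilibrium is not one-sided, so 19 is drawn off by separation and 18 is recycled.

**Step 14**
Reactants: 19 equatorial bromoketone
Product: 20 bis(triethylsilyl) ether of the target, ring B (1R,3R,4S)-3-bromo-4-hydroxy-4-methylcyclohexyl
Conditions: MeMgBr, Et2O–toluene, −78 °C; aq. NH4Cl at −78 °C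
Reagents that add atoms: methylmagnesium bromide, C[Mg]Br
Why: Grignard addition to a 2-halocyclohexanone, which places methyl trans to the halogen; on the locked chair this is equatorial attack, giving equatorial CH3 and axial OH cis to the equatorial bromine, and the cold quench prevents rearrangement of the magnesium bromohydrinate.

**Step 15**
Reactants: 20 protected bromohydrin
Product: 21 target, (1S,2S,3R,4S)-3-{2-[(1R,3R,4S)-3-bromo-4-hydroxy-4-methylcyclohexyl]prop-2-en-1-yl}-1-methyl-4-(prop-1-en-2-yl)cyclohexane-1,2-diol
Conditions: HF·pyridine, pyridine, THF, 0 → 23 °C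
Reagents that add atoms: none
Why: Buffered fluoride desilylation removes both triethylsilyl ethers without the basicity that could disturb the bromohydrin and without acid strong enough to protonate the 1,1-disubstituted alkenes.

**Compound list**

1 | (S)-(+)-carvone | CC1=CC[C@@H](CC1=O)C(C)=C | starting material
2 | (1S,4S,6S)-carvone epoxide | C1[C@@H](C(=C)C)C[C@@H]2O[C@]2(C)C1=O | intermediate
3 | epoxy alcohol (C2 epimers, present as aluminate) | C1[C@@H](C(=C)C)C[C@@H]2O[C@]2(C)C1O | intermediate
4 | (1S,4S)-1-methyl-4-(prop-1-en-2-yl)cyclohexane-1,2-diol (C2 epimers) | C1[C@@H](C(=C)C)CC[C@](C)(O)C1O | intermediate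
5 | (2S,5S)-2-hydroxy-2-methyl-5-(prop-1-en-2-yl)cyclohexan-1-one | C1[C@@H](C(=C)C)CC[C@](C)(O)C1=O | intermediate
6 | (2S,5S)-2-methyl-5-(prop-1-en-2-yl)-2-(triethylsilyloxy)cyclohexan-1-one | C1[C@@H](C(=C)C)CC[C@](C)(O[Si](CC)(CC)CC)C1=O | intermediate
7 | 2-bromo-N-methoxy-N-methylacetamide | CON(C)C(=O)CBr | starting material
8 | lithium enolate of 6 | [Li+].[O-]C1=C[C@@H](C(=C)C)CC[C@]1(C)O[Si](CC)(CC)CC | intermediate
9 | keto Weinreb amide | CON(C)C(=O)C[C@@H]1[C@@H](C(=C)C)CC[C@](C)(O[Si](CC)(CC)CC)C1=O | intermediate
10 | hydroxy Weinreb amide | CON(C)C(=O)C[C@@H]1[C@@H](C(=C)C)CC[C@](C)(O[Si](CC)(CC)CC)[C@H]1O | intermediate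
11 | bis(triethylsilyl) Weinreb amide | CON(C)C(=O)C[C@@H]1[C@@H](C(=C)C)CC[C@](C)(O[Si](CC)(CC)CC)[C@H]1O[Si](CC)(CC)CC | intermediate
12 | magnesium hemiaminal (tetrahedral adduct, new carbon uncontrolled) | C=CC([O-])(N(C)OC)C[C@@H]1[C@@H](C(=C)C)CC[C@](C)(O[Si](CC)(CC)CC)[C@H]1O[Si](CC)(CC)CC.[Mg+2].[Br-] | intermediate
13 | ring-A vinyl ketone | C=CC(=O)C[C@@H]1[C@@H](C(=C)C)CC[C@](C)(O[Si](CC)(CC)CC)[C@H]1O[Si](CC)(CC)CC | intermediate
14 | methyl vinyl ketone | CC(=O)C=C | starting material
15 | 2-(triisopropylsilyloxy)buta-1,3-diene | C=CC(=C)O[Si](C(C)C)(C(C)C)C(C)C | intermediate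
16 | Diels–Alder ketone, (1'R) | O=C(C[C@@H]1[C@@H](C(=C)C)CC[C@](C)(O[Si](CC)(CC)CC)[C@H]1O[Si](CC)(CC)CC)[C@@H]2CCC(O[Si](C(C)C)(C(C)C)C(C)C)=CC2 | intermediate
17 | methylenated enol silane | C=C(C[C@@H]1[C@@H](C(=C)C)CC[C@](C)(O[Si](CC)(CC)CC)[C@H]1O[Si](CC)(CC)CC)[C@@H]2CCC(O[Si](C(C)C)(C(C)C)C(C)C)=CC2 | intermediate
18 | trans (axial) bromoketone | C=C(C[C@@H]1[C@@H](C(=C)C)CC[C@](C)(O[Si](CC)(CC)CC)[C@H]1O[Si](CC)(CC)CC)[C@@H]2CCC(=O)[C@@H](Br)C2 | intermediate
19 | cis (equatorial) bromoketone | C=C(C[C@@H]1[C@@H](C(=C)C)CC[C@](C)(O[Si](CC)(CC)CC)[C@H]1O[Si](CC)(CC)CC)[C@@H]2CCC(=O)[C@H](Br)C2 | intermediate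
20 | bis(triethylsilyl) ether of the target | C=C(C[C@@H]1[C@@H](C(=C)C)CC[C@](C)(O[Si](CC)(CC)CC)[C@H]1O[Si](CC)(CC)CC)[C@@H]2CC[C@](C)(O)[C@H](Br)C2 | intermediate
21 | CNP0422107.2 | C=C(C[C@@H]1[C@@H](C(=C)C)CC[C@](C)(O)[C@H]1O)[C@@H]1CC[C@](C)(O)[C@H](Br)C1 | target

**Total steps:** 15. **Longest linear sequence:** 14 (steps 1–8 and 10–15).

**Steps most likely to fail**

**Step 10.**
- The catalyst may also bind through the carbonyl lone pair on the CH2 side, which offers an α-C–H of its own, and that would erode facial selectivity.
- Traces of free acid may strip silyl groups.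
- The addition may stop at the Mukaiyama–Michael stage without ring closure.

The fallback gives up catalyst control and uses the acidity of C1' instead. It sets out from 13 and 15. These are heated without catalyst in toluene at 90 °C, where the silyloxy group still directs para. This should give 16 together with its ring-B (1'S) epimer F1. The two are separated by chromatography. F1 is re-equilibrated with DBU in toluene, since C1' is α to the ketone, and separated again. The route is rejoined at 16.

**Step 13.**
- The exchange equilibrium may sit on the side of the axial bromide, because the equatorial C–Br dipole is aligned with C=O.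
- The exchange may be slow.
- Loss of HBr may set in.

The fallback replaces thermodynamic control by kinetic protonation. It sets out from 18, or from the 18/19 mixture. Soft enolisation with Me3SiOTf and Et3N in CH2Cl2, under equilibrating conditions, goes toward the more acidic C3'–H and gives the 2-bromo enol trimethylsilyl ether F2. Treatment with Bu4NF buffered with AcOH in THF at −78 °C frees the bromo enolate. This is protonated along the axial trajectory, which turns bromine into the equatorial position. The route is rejoined at 19.

**Step 14.**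
- An equatorial bromine offers no stereoelectronic bias, so some attack from the axial side may occur.
- The basic Grignard reagent may enolise the ketone.
- The magnesium bromohydrinate may rearrange on warming.

The fallback uses the kinetic axial bromide, where attack anti to C–Br is enforced, and corrects C1' afterwards by equilibration. It sets out from 13 and 15.
- The cycloaddition is run with the (R)-configured oxazaborolidine and (CF3SO2)2NH to make the (1'S) adduct F1 on purpose.
- NBS in THF at −78 °C gives the trans (axial) bromo diketone F3, which already has the C3' configuration of the target.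
- MeTi(OiPr)3 in Et2O at −20 °C adds chemoselectively to the activated ring ketone, anti to bromine, and gives the bromohydrin ketone F4.
- K2CO3 in MeOH at 23 °C epimerises C1', α to the remaining ketone. This gives the isomer F5, in which the side chain, bromine and methyl are all equatorial.
- Cp2TiMe2 in toluene at 70 °C then methylenates the ketone.

The route is rejoined at 20.

**Further compounds**

F1 | step 10 | (1'S) epimer of Diels–Alder ketone 16 | O=C(C[C@@H]1[C@@H](C(=C)C)CC[C@](C)(O[Si](CC)(CC)CC)[C@H]1O[Si](CC)(CC)CC)[C@H]2CCC(O[Si](C(C)C)(C(C)C)C(C)C)=CC2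
F2 | step 13 | 2-bromo enol trimethylsilyl ether of 18/19 | C=C(C[C@@H]1[C@@H](C(=C)C)CC[C@](C)(O[Si](CC)(CC)CC)[C@H]1O[Si](CC)(CC)CC)[C@@H]2CCC(O[Si](C)(C)C)=C(Br)C2
F3 | step 14 | (1'S,3'R) trans bromo diketone | O=C(C[C@@H]1[C@@H](C(=C)C)CC[C@](C)(O[Si](CC)(CC)CC)[C@H]1O[Si](CC)(CC)CC)[C@H]2CCC(=O)[C@H](Br)C2
F4 | step 14 | (1'S,3'R,4'S) bromohydrin ketone | O=C(C[C@@H]1[C@@H](C(=C)C)CC[C@](C)(O[Si](CC)(CC)CC)[C@H]1O[Si](CC)(CC)CC)[C@H]2CC[C@](C)(O)[C@H](Br)C2
F5 | step 14 | (1'R,3'R,4'S) bromohydrin ketone | O=C(C[C@@H]1[C@@H](C(=C)C)CC[C@](C)(O[Si](CC)(CC)CC)[C@H]1O[Si](CC)(CC)CC)[C@@H]2CC[C@](C)(O)[C@H](Br)C2
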